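**Retrosynthetic overview**
1. Onind is an aromatic ring B (phlorisobutyrophenone) whose two free ring carbons each carry, through a CH2 bridge, one of two identical dearomatised rings A and C (isobutyrylfilicinic acid). The molecule has a mirror plane and no stereocentre. Both bridges are cut at the CH2–C(ring A/C) bond, giving a bis(aminomethyl) ring B and two molecules of one monomer.
2. Enabling feature: in ring A (and C) the four-carbon run CMe2–C(OH)=CH–C(OH) is the chain Me2CH–CO–CH2–CO of isobutyrylacetate. The other two ring carbons, C(=O) and C(acyl), together with the exocyclic isobutyryl group are the same chain again. The ring is therefore a head-to-tail dimer of one commercial β-keto ester.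
3. Key disconnection: the CMe2–C(=O) bond and the C(OH)–C(acyl) bond of the outer ring. Both are made in one flask by a formal [4+2] double Claisen self-condensation of the dianion and the mono-enolate of methyl 4-methyl-3-oxopentanoate. This sets the quaternary carbon, the triketone pattern and the acyl group together, and supplies 24 of the 36 carbons.
4. Ring order: rings A and C are formed first, in one batch in step 1. Ring B is bought as phloroglucinol, then acylated and aminomethylated. The last step forms no ring and only joins A, B and C.

Key step: step 1

Remark on the chemistry: all β-triketone and enol units tautomerise freely. Every SMILES keeps the enol tautomer in which the target is drawn, enolate salts are written as carbanions, and no compound of the route has a stereocentre.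

Step 1
Reactants: 1 methyl 4-methyl-3-oxopentanoate (methyl isobutyrylacetate; two molecules per molecule of product)
Product: 5 isobutyrylfilicinic acid, via sodium enolate 2 (not isolated), via sodium lithium dianion 3 (not isolated), via triketo ester 4 (not isolated)
Conditions: NaH (1.0 equiv), THF, 0 °C; n-BuLi (0.5 equiv), 0 °C, then reflux; AcOH (1.0 equiv), MeOH, 50 °C; 1 M HCl work-up
Reagents that add atoms: none
Why: NaH turns all of 1 into enolate 2 and n-BuLi then removes the isopropyl methine proton from half of it, so that dianion 3 (nucleophilic at its last-formed, tertiary carbanion) and enolate 2 (electrophilic only at its ester carbon) are present in equal amounts; attack of the Me2C carbon of 3 on the ester carbon of 2 with loss of methoxide makes the CMe2–C(=O) bond and gives 4 as its bis-enolate, in which both ketones next to the new quaternary carbon are shielded as enolates against retro-Claisen cleavage. Ring closure can begin in the refluxing mixture and is completed by partial neutralisation with AcOH, which leaves the more acidic 1,3-diketone site deprotonated and frees the β-keto ester, so that the diketone carbon closes on the ester carbonyl (6-(enolexo)-exo-trig Dieckmann-type Claisen closure, helped by the Thorpe–Ingold effect of the gem-dimethyl group) to make the C(OH)–C(acyl) bond and the outer ring. The closest known reaction types are the thermal self-condensation of acetoacetate dianions (the γ-carbon of one molecule is acylated by the ester of a second and the chain cyclises in the same flask), the γ-acylation of β-keto ester dianions by esters, and the Claisen-mode cyclisation of 3,5,7-triketo esters to acylphloroglucinols under acetate buffer. No stereocentre is formed. The step needs γ- over α-attack (secured by the higher basicity of the tertiary carbanion of 3), head-to-tail pairing (secured by the half equivalent of n-BuLi) and Claisen over aldol closure, which is secured because at the mono-anion stage only the diketone carbon is nucleophilic and only the ester is uncharged, the aldol acceptor is a hindered isopropyl ketone, the gem-dimethyl carbon forbids aromatisation of an aldol product, and 5 leaves all reversible side equilibria as a strongly stabilised vinylogous tricarbonyl anion.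

Step 2
Reactants: 6 phloroglucinol; 7 isobutyryl chloride
Product: 8 phlorisobutyrophenone
Conditions: AlCl3 (4 equiv), CH2Cl2/MeNO2, 0 to 40 °C; ice/HCl work-up
Reagents that add atoms: none
Why: Friedel–Crafts C-acylation of a very electron-rich arene, in which the first acyl group deactivates the ring and chelates AlCl3, so that one equivalent of 7 should stop at the monoketone.

Step 3
Reactants: 8 phlorisobutyrophenone; 9 bis(dimethylamino)methane (2.2 equiv)
Product: 10 3,5-bis[(dimethylamino)methyl]phlorisobutyrophenone
Conditions: 1,4-dioxane, 0 °C to rt; product collected and used without chromatography
Reagents that add atoms: none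
Why: Phenol Mannich reaction with a preformed aminal, in which the acidic phenol protonates 9 to release the iminium ion, this attacks the two equivalent and strongly activated free ring carbons, and the absence of free formaldehyde suppresses diarylmethane formation.

Step 4
Reactants: 10 3,5-bis[(dimethylamino)methyl]phlorisobutyrophenone; 5 isobutyrylfilicinic acid (2.1 equiv)
Product: 14 onind, via quinone methide 11 (not isolated), via mono-adduct 12 (not isolated), via second quinone methide 13 (not isolated)
Conditions: 1,4-dioxane, 60 °C, N2 sweep; 1 M HCl wash
Reagents that add atoms: none
Why: Alkylation of a cyclic 1,3-dicarbonyl compound by a phenolic Mannich base through o-quinone methides, in which acidic 5 protonates the amine, dimethylamine leaves, and the only free nucleophilic carbon of 5 (the ring CH between the two enolic carbons) adds in Michael fashion with rearomatisation, twice, while homocoupling is excluded because 10 has no free ring carbon and 5 carries no electrophilic CH2.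

**Compound list**
1 | methyl 4-methyl-3-oxopentanoate (methyl isobutyrylacetate) | COC(=O)CC(=O)C(C)C | starting material
2 | sodium enolate of 1 | [Na+].COC(=O)[CH-]C(=O)C(C)C | intermediate
3 | sodium lithium dianion of 1 (α-carbon and isopropyl carbon deprotonated) | [Na+].[Li+].COC(=O)[CH-]C(=O)[C-](C)C | intermediate
4 | methyl 4,4,8-trimethyl-3,5,7-trioxononanoate (present as its enolates) | COC(=O)CC(=O)C(C)(C)C(=O)CC(=O)C(C)C | intermediate
5 | isobutyrylfilicinic acid, 3,5-dihydroxy-6,6-dimethyl-2-(2-methylpropanoyl)cyclohexa-2,4-dien-1-one | CC(C)C(=O)C1=C(O)C=C(O)C(C)(C)C1=O | intermediate
6 | phloroglucinol (benzene-1,3,5-triol) | Oc1cc(O)cc(O)c1 | starting material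
7 | isobutyryl chloride | CC(C)C(=O)Cl | starting material
8 | phlorisobutyrophenone, 2-methyl-1-(2,4,6-trihydroxyphenyl)propan-1-one | CC(C)C(=O)c1c(O)cc(O)cc1O | intermediate
9 | bis(dimethylamino)methane | CN(C)CN(C)C | starting material
10 | 1-{3,5-bis[(dimethylamino)methyl]-2,4,6-trihydroxyphenyl}-2-methylpropan-1-one | CC(C)C(=O)c1c(O)c(CN(C)C)c(O)c(CN(C)C)c1O | intermediate
11 | o-quinone methide from 10 by loss of one dimethylamine | CC(C)C(=O)C1=C(O)C(CN(C)C)=C(O)C(=C)C1=O | intermediate
12 | mono-adduct: ring B carrying one CH2-linked outer ring and one remaining CH2NMe2 group | CC(C)C(=O)c1c(O)c(CN(C)C)c(O)c(CC2=C(O)C(C)(C)C(=O)C(C(=O)C(C)C)=C2O)c1O | intermediate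
13 | o-quinone methide from 12 by loss of dimethylamine | CC(C)C(=O)C1=C(O)C(CC2=C(O)C(C)(C)C(=O)C(C(=O)C(C)C)=C2O)=C(O)C(=C)C1=O | intermediate
14 | onind, 1-[2,4,6-trihydroxy-3,5-bis({2,6-dihydroxy-3,3-dimethyl-4-oxo-5-(2-methylpropanoyl)cyclohexa-1,5-dien-1-yl}methyl)phenyl]-2-methylpropan-1-one | CC(C)C(=O)C1=C(O)C(Cc2c(O)c(CC3=C(O)C(C)(C)C(=O)C(C(=O)C(C)C)=C3O)c(O)c(C(=O)C(C)C)c2O)=C(O)C(C)(C)C1=O | target

Total step count: 4. Longest linear sequence: 3 (6 → 8 → 10 → 14). The branch 1 → 5 → 14 has 2 steps.

**Steps most likely to fail**

1. Step 1. The tertiary carbanion of 3 may be acylated too slowly by an ester that is deactivated as its enolate. Proton exchange, loss of methoxide to a ketene and head-to-head self-condensation with O-cyclisation could then take over. The open chain may also cleave again by retro-Claisen reaction before it closes.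
   - Fallback (outer ring made from an aromatic ring instead of an open chain): it sets out from 8.
   - 8 is C-methylated twice at one ring carbon with MeI and NaOMe in MeOH, which is the known dearomatising alkylation of acylphloroglucinols.
   - The reaction passes through 1-(2,4,6-trihydroxy-3-methylphenyl)-2-methylpropan-1-one F1 and comes back to the route at 5.

2. Step 4. Bridges already formed may reopen by retro-Michael cleavage in the warm, amine-containing medium, which would move CH2 units between the partners. The second coupling may also lag behind the first.
   - Fallback (reversed polarity): it sets out from 5 and 9.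
   - Aminomethylation of the free ring CH of 5 gives 4-[(dimethylamino)methyl]-3,5-dihydroxy-6,6-dimethyl-2-(2-methylpropanoyl)cyclohexa-2,4-dien-1-one F2.
   - Two equivalents of F2 are warmed with 8 and catalytic Et3N in THF.
   - Loss of dimethylamine unmasks an exocyclic methylene triketone on the outer ring, and the two free ring carbons of 8 add to it (double Michael-type Friedel–Crafts alkylation of an acylphloroglucinol by alkylidene triketones).
   - The sequence comes back to the route at 14.

3. Step 3. The second aminomethylation may stay incomplete, or the product may lose dimethylamine during the reaction and oligomerise through attack of its own heteroatoms on the quinone methide.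
   - Fallback (bridge carbon brought in at the aldehyde level): it sets out from 8.
   - Double Vilsmeier–Haack formylation (POCl3, DMF) gives 2,4,6-trihydroxy-5-(2-methylpropanoyl)benzene-1,3-dicarbaldehyde F3.
   - F3 is combined with 5 (2 equiv), Hantzsch ester and catalytic L-proline in a three-component reductive alkylation (Knoevenagel condensation followed in the same flask by conjugate hydride transfer).
   - This bypasses 10 and comes back to the route at 14.

**Further compounds**
F1 | step 1 | 1-(2,4,6-trihydroxy-3-methylphenyl)-2-methylpropan-1-one | CC(C)C(=O)c1c(O)cc(O)c(C)c1O
F2 | step 4 | 4-[(dimethylamino)methyl]-3,5-dihydroxy-6,6-dimethyl-2-(2-methylpropanoyl)cyclohexa-2,4-dien-1-one | CC(C)C(=O)C1=C(O)C(CN(C)C)=C(O)C(C)(C)C1=O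
F3 | step 3 | 2,4,6-trihydroxy-5-(2-methylpropanoyl)benzene-1,3-dicarbaldehyde | CC(C)C(=O)c1c(O)c(C=O)c(O)c(C=O)c1O
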